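Retrosynthesis: ring C is opened at O1–C2 (oxa-Michael) and then at C8a–O1 and C4a–C4 in one cut (aryne insertion into a carboxylic acid C–O bond), which gives 3,4-dimethoxybenzyne (ring A) and 3-(2,3,4,6-tetramethoxyphenyl)propiolic acid (ring B with C2, C3 and C4).
Enabling feature: on ring A the positions C8a, C4a, C5 and C6 are substituted in an unbroken row (ring oxygen O1, carbonyl carbon C4, two methoxy groups); the adjacent carbons C8a and C4a are therefore the former triple bond of a benzyne, and the methoxy group on C5, next to C4a, decides which of the two receives oxygen.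
Ring A half: 3,4-dimethoxyphenol is carbamoylated, silylated at C2 by directed metalation and converted into the ortho-silyl aryl triflate (three steps).
Ring B half: 3,4,5-trimethoxyphenol is methylated, formylated (C1'–C2), homologated by Corey–Fuchs olefination (C2–C3) and carboxylated (C3–C4) (four steps).
Order of rings: A and B are purchased benzenoid rings; the pyranone ring C is the only ring built and closes last, in the same pot as the union of the two halves.
Stereochemistry: nothing to set; the target has no stereocentre and no stereogenic double bond.

Key step: step 8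

Remark: flavone numbering is used (O1, C2, C3, C4, C4a, C5 to C8, C8a; ring B primed); species that exist as salts in the flask are listed by their neutral formulas unless the counter-ion is given.

Step 1
Reactants: 1 3,4-dimethoxyphenol
Product: 2 3,4-dimethoxyphenyl N-isopropylcarbamate
Conditions: i-PrNCO, Et3N (cat.), CH2Cl2, rt
Reagents that add atoms: isopropyl isocyanate CC(C)N=C=O
Why: Amine-catalysed carbamoylation (addition of the phenol O–H across the isocyanate C=N) is clean for electron-rich phenols and installs a carbamate that directs ortho-metalation strongly yet can later be removed under mild base.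

Step 2
Reactants: 2 3,4-dimethoxyphenyl N-isopropylcarbamate
Product: 6 3,4-dimethoxy-2-(trimethylsilyl)phenyl N-isopropylcarbamate, via N-TBS carbamate 3 (not isolated), via 2-lithio N-TBS carbamate 4 (not isolated), via N-TBS 2-TMS carbamate 5 (not isolated)
Conditions: TBSOTf, TMEDA, Et2O, 0 °C to rt; n-BuLi (2 equiv), TMEDA, −78 °C; TMSCl, −78 °C to rt; aq. NaHSO4
Reagents that add atoms: chlorotrimethylsilane C[Si](C)(C)Cl
Why: Directed ortho-metalation: once the acidic N–H is masked in the flask as N–Si, n-BuLi/TMEDA should remove the C2 proton, the most acidic ring hydrogen because it lies between the carbamate oxygen and the C3 methoxy group, TMSCl traps the aryllithium and the acidic work-up hydrolyses the N–Si bond; the C2 regiochemistry is to be confirmed by the expected pair of ortho-coupled aromatic doublets (H5/H6), since a C6 silyl isomer would lead to the wrong aryne.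

Step 3
Reactants: 6 3,4-dimethoxy-2-(trimethylsilyl)phenyl N-isopropylcarbamate
Product: 8 3,4-dimethoxy-2-(trimethylsilyl)phenyl trifluoromethanesulfonate, via 3,4-dimethoxy-2-(trimethylsilyl)phenol 7 (not isolated)
Conditions: Et2NH, DBU, MeCN, 40 °C; then PhNTf2, rt
Reagents that add atoms: N-phenylbis(trifluoromethanesulfonimide) O=S(=O)(N(c1ccccc1)S(=O)(=O)C(F)(F)F)C(F)(F)F
Why: E1cB cleavage of the N-monosubstituted carbamate (DBU removes the N–H, the phenoxide is expelled and diethylamine scavenges the isopropyl isocyanate as a urea) followed by O-sulfonylation of the phenoxide with PhNTf2 is the established one-pot entry to ortho-silylaryl triflates and spares the protodesilylation-prone free silylphenol from isolation.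

Step 4
Reactants: 9 3,4,5-trimethoxyphenol
Product: 10 1,2,3,5-tetramethoxybenzene
Conditions: MeI, K2CO3, acetone, reflux
Reagents that add atoms: iodomethane CI
Why: Williamson O-methylation of the only free hydroxyl group, the potassium phenoxide being an unhindered nucleophile for the SN2 reaction with MeI.

Step 5
Reactants: 10 1,2,3,5-tetramethoxybenzene
Product: 12 2,3,4,6-tetramethoxybenzaldehyde, via aryliminium dichlorophosphate 11 (not isolated)
Conditions: POCl3, DMF, 0 °C to 60 °C; then ice-water
Reagents that add atoms: N,N-dimethylformamide CN(C)C=O; water O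
Why: Vilsmeier–Haack formylation (electrophilic aromatic substitution by the chloroiminium ion): the two free ring positions are equivalent by symmetry, each is ortho to two methoxy groups and para to a third, and the deactivating iminium group prevents a second formylation.

Step 6
Reactants: 12 2,3,4,6-tetramethoxybenzaldehyde
Product: 13 2-(2,2-dibromovinyl)-1,3,4,5-tetramethoxybenzene
Conditions: CBr4, PPh3, Zn dust, CH2Cl2, rt
Reagents that add atoms: carbon tetrabromide BrC(Br)(Br)Br
Why: Corey–Fuchs (Ramirez) dibromo-olefination, a Wittig reaction of the aldehyde with Ph3P=CBr2 made in the flask, the Zn variant keeping the medium free of Ph3PBr2 and of acid.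

Step 7
Reactants: 13 2-(2,2-dibromovinyl)-1,3,4,5-tetramethoxybenzene
Product: 15 3-(2,3,4,6-tetramethoxyphenyl)propiolic acid, via lithium arylacetylide 14 (not isolated)
Conditions: n-BuLi (2.1 equiv), THF, −78 °C; CO2, −78 °C to 0 °C; cold 1 M HCl
Reagents that add atoms: carbon dioxide O=C=O
Why: Second stage of the Corey–Fuchs sequence: bromine–lithium exchange and a Fritsch–Buttenberg–Wiechell 1,2-shift give the terminal alkyne, which the second equivalent of n-BuLi deprotonates to the acetylide that adds to CO2; holding the base near two equivalents at −78 °C should spare the ring C–H flanked by two methoxy groups, and cold acidification with cold storage should suppress loss of CO2 from the acid.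

Step 8
Reactants: 15 3-(2,3,4,6-tetramethoxyphenyl)propiolic acid; 8 3,4-dimethoxy-2-(trimethylsilyl)phenyl trifluoromethanesulfonate
Product: 18 5,6,2',3',4',6'-hexamethoxyflavone, via 3,4-dimethoxybenzyne 16 (not isolated), via ortho-hydroxyaryl ynone 17 (not isolated)
Conditions: 8 (1.5 equiv), CsF (4 equiv), THF, 125 °C, sealed tube
Reagents that add atoms: none
Why: CsF deprotonates acid 15 and removes the silyl group of 8 with loss of triflate to release aryne 16; the carboxylate oxygen bonds to the aryne carbon remote from the flanking methoxy group (the future C8a), and the aryl anion thus formed at the future C4a attacks the neighbouring ester carbonyl through a four-membered tetrahedral intermediate that opens to the ortho-acyl phenoxide 17, so that the aryne ends up inserted into the C–O bond of the acid. The closest known reaction type is the fluoride-triggered C–O insertion of arynes into carboxylic acids (an anionic Fries-type 1,3 O-to-C acyl shift), which gives ortho-hydroxyaryl ketones and, with arylpropiolic acids, flavones in one pot; it is applied here to a 3,4-dialkoxybenzyne and an electron-rich, di-ortho-substituted propiolic acid. Ring C, the only ring formed, closes by 6-endo-dig oxa-Michael addition of the phenoxide O1 to the ynone β-carbon C2, and the single acidic proton of 15 ends up on C3; no stereocentre is created. Two selectivities are required: addition to the unsymmetrical aryne must be regioselective, which the σ-withdrawing methoxy group on C5 secures by stabilising negative charge on the adjacent ring carbon, so that the nucleophile bonds to the distal carbon C8a and the carbanion, hence the acyl group, sits at C4a; and closure must be 6-endo rather than 5-exo (flavone, not aurone), which the polarisation of the ynone toward its β-carbon secures, any surviving 17 being closable with diethylamine, which adds to C2 and cyclises through the enaminone. The high temperature is chosen so that the aryl anion acylates itself instead of being quenched by a proton, the rod-like propynoyl group is small enough to migrate into the position between the oxygen and the methoxy substituent, and cyclisation should consume the phenoxide before further aryne can O-arylate it.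

Compound list
1 | 3,4-dimethoxyphenol | COc1ccc(O)cc1OC | starting material
2 | 3,4-dimethoxyphenyl N-isopropylcarbamate | COc1ccc(OC(=O)NC(C)C)cc1OC | intermediate
3 | 3,4-dimethoxyphenyl N-(tert-butyldimethylsilyl)-N-isopropylcarbamate (not isolated) | COc1ccc(OC(=O)N(C(C)C)[Si](C)(C)C(C)(C)C)cc1OC | intermediate
4 | 2-lithio-3,4-dimethoxyphenyl N-(tert-butyldimethylsilyl)-N-isopropylcarbamate (not isolated) | COc1ccc(OC(=O)N(C(C)C)[Si](C)(C)C(C)(C)C)c([Li])c1OC | intermediate
5 | 3,4-dimethoxy-2-(trimethylsilyl)phenyl N-(tert-butyldimethylsilyl)-N-isopropylcarbamate (not isolated) | COc1ccc(OC(=O)N(C(C)C)[Si](C)(C)C(C)(C)C)c([Si](C)(C)C)c1OC | intermediate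
6 | 3,4-dimethoxy-2-(trimethylsilyl)phenyl N-isopropylcarbamate | COc1ccc(OC(=O)NC(C)C)c([Si](C)(C)C)c1OC | intermediate
7 | 3,4-dimethoxy-2-(trimethylsilyl)phenol (not isolated; present as its phenoxide) | COc1ccc(O)c([Si](C)(C)C)c1OC | intermediate
8 | 3,4-dimethoxy-2-(trimethylsilyl)phenyl trifluoromethanesulfonate | COc1ccc(OS(=O)(=O)C(F)(F)F)c([Si](C)(C)C)c1OC | intermediate
9 | 3,4,5-trimethoxyphenol | COc1cc(O)cc(OC)c1OC | starting material
10 | 1,2,3,5-tetramethoxybenzene | COc1cc(OC)c(OC)c(OC)c1 | intermediate
11 | N,N-dimethyl-1-(2,3,4,6-tetramethoxyphenyl)methaniminium dichlorophosphate (not isolated) | COc1cc(OC)c(C=[N+](C)C)c(OC)c1OC.[O-]P(=O)(Cl)Cl | intermediate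
12 | 2,3,4,6-tetramethoxybenzaldehyde | COc1cc(OC)c(C=O)c(OC)c1OC | intermediate
13 | 2-(2,2-dibromovinyl)-1,3,4,5-tetramethoxybenzene | COc1cc(OC)c(C=C(Br)Br)c(OC)c1OC | intermediate
14 | lithium (2,3,4,6-tetramethoxyphenyl)acetylide (not isolated) | COc1cc(OC)c(C#C[Li])c(OC)c1OC | intermediate
15 | 3-(2,3,4,6-tetramethoxyphenyl)propiolic acid | COc1cc(OC)c(C#CC(=O)O)c(OC)c1OC | intermediate
16 | 3,4-dimethoxybenzyne (transient, not isolated) | COC1=C(OC)C#CC=C1 | intermediate
17 | 1-(6-hydroxy-2,3-dimethoxyphenyl)-3-(2,3,4,6-tetramethoxyphenyl)prop-2-yn-1-one (not isolated; formed as its cesium phenoxide) | COc1cc(OC)c(C#CC(=O)c2c(O)ccc(OC)c2OC)c(OC)c1OC | intermediate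
18 | 5,6,2',3',4',6'-hexamethoxyflavone | COc1cc(OC)c(-c2cc(=O)c3c(OC)c(OC)ccc3o2)c(OC)c1OC | target

Total step count: 8 (steps 1 to 3 for the ring A half, steps 4 to 7 for the ring B half, step 8 for the union).
Longest linear sequence: 5 steps (9 to 10 to 12 to 13 to 15 to 18; steps 4, 5, 6, 7 and 8).

Steps most likely to fail

Step 8. The aryl anion may pick up a proton before the acyl shift, so that the sequence stops at the aryl propiolate. The cesium arylpropiolate may lose CO2 at 125 °C before the aryne is released. The phenoxide may be O-arylated by a second aryne, or closure may go 5-exo. The fallback sets out from triflate 8, with aldehyde 12 as partner, and comes back to the route at target 18. Aryne 16 is released from 8 as before (CsF, THF, 125 °C) but is intercepted by acetic acid, the simplest partner of the same C–O insertion. This should give 1-(6-hydroxy-2,3-dimethoxyphenyl)ethanone F1 under the same regiochemical control, without an alkyne that can decarboxylate or cyclise the wrong way. Claisen–Schmidt condensation of F1 with aldehyde 12 (KOH, EtOH, rt) should give (E)-1-(6-hydroxy-2,3-dimethoxyphenyl)-3-(2,3,4,6-tetramethoxyphenyl)prop-2-en-1-one F2. Oxidative cyclisation of F2 with catalytic I2 in DMSO at 130 °C (oxa-Michael closure to the flavanone, then dehydrogenation) closes ring C and delivers 18.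

Step 7. Excess n-BuLi may metalate the ring C–H that lies between two methoxy groups, which would lead to ring carboxylation. The electron-rich acid may also lose CO2 during acidic work-up or on standing. The fallback sets out from aldehyde 12 and comes back to the route at acid 15, and it uses no organolithium. Seyferth–Gilbert homologation of 12 with the Ohira–Bestmann reagent (dimethyl (1-diazo-2-oxopropyl)phosphonate, K2CO3, MeOH, rt) should give 2-ethynyl-1,3,4,5-tetramethoxybenzene F3. Catalytic C–H carboxylation of the terminal alkyne (CO2, AgI cat., Cs2CO3, DMF, 50 °C) should give cesium 3-(2,3,4,6-tetramethoxyphenyl)propiolate F4, which can be stored as the salt. Acid 15 is liberated with cold dilute HCl immediately before step 8.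

Step 2. Metalation may leak to C6, because the C3 methoxy group, held in place by its C4 neighbour, shields C2. Trapping of the crowded carbanion by TMSCl may also be slow enough for the carbamoyl group to migrate to carbon (anionic ortho-Fries shift). No intermediate of the route can be diverted, because the oxygen pattern is already fixed in 1. The fallback therefore sets out at the level of compound 1, which is replaced by commercial 2,3-dimethoxyphenol F5, and it comes back to the route at aryne 16 in step 8. In F5 only one position ortho to the phenol oxygen is free, so the regiochemistry of silylation is not in question and the silyl group ends up next to a hydrogen instead of a methoxy group.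
- Carbamoylation as in step 1 gives 2,3-dimethoxyphenyl N-isopropylcarbamate F6.
- The protocol of step 2 passes through 2,3-dimethoxyphenyl N-(tert-butyldimethylsilyl)-N-isopropylcarbamate F7, then 6-lithio-2,3-dimethoxyphenyl N-(tert-butyldimethylsilyl)-N-isopropylcarbamate F8, then 2,3-dimethoxy-6-(trimethylsilyl)phenyl N-(tert-butyldimethylsilyl)-N-isopropylcarbamate F9. Work-up gives 2,3-dimethoxy-6-(trimethylsilyl)phenyl N-isopropylcarbamate F10.
- The protocol of step 3 gives, by way of 2,3-dimethoxy-6-(trimethylsilyl)phenol F11, 2,3-dimethoxy-6-(trimethylsilyl)phenyl trifluoromethanesulfonate F12.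
- With CsF, F12 loses the silyl group and triflate from the same two ring carbons in the opposite sense and so releases the identical aryne 16. Step 8 is then run unchanged with F12 in place of 8.

Further compounds
F1 | step 8 | 1-(6-hydroxy-2,3-dimethoxyphenyl)ethanone | CC(=O)c1c(O)ccc(OC)c1OC
F2 | step 8 | (E)-1-(6-hydroxy-2,3-dimethoxyphenyl)-3-(2,3,4,6-tetramethoxyphenyl)prop-2-en-1-one | COc1cc(OC)c(/C=C/C(=O)c2c(O)ccc(OC)c2OC)c(OC)c1OC
F3 | step 7 | 2-ethynyl-1,3,4,5-tetramethoxybenzene | COc1cc(OC)c(C#C)c(OC)c1OC
F4 | step 7 | cesium 3-(2,3,4,6-tetramethoxyphenyl)propiolate | COc1cc(OC)c(C#CC(=O)[O-])c(OC)c1OC.[Cs+]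
F5 | step 2 | 2,3-dimethoxyphenol | COc1cccc(O)c1OC
F6 | step 2 | 2,3-dimethoxyphenyl N-isopropylcarbamate | COc1cccc(OC(=O)NC(C)C)c1OC
F7 | step 2 | 2,3-dimethoxyphenyl N-(tert-butyldimethylsilyl)-N-isopropylcarbamate | COc1cccc(OC(=O)N(C(C)C)[Si](C)(C)C(C)(C)C)c1OC
F8 | step 2 | 6-lithio-2,3-dimethoxyphenyl N-(tert-butyldimethylsilyl)-N-isopropylcarbamate | COc1ccc([Li])c(OC(=O)N(C(C)C)[Si](C)(C)C(C)(C)C)c1OC
F9 | step 2 | 2,3-dimethoxy-6-(trimethylsilyl)phenyl N-(tert-butyldimethylsilyl)-N-isopropylcarbamate | COc1ccc([Si](C)(C)C)c(OC(=O)N(C(C)C)[Si](C)(C)C(C)(C)C)c1OC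
F10 | step 2 | 2,3-dimethoxy-6-(trimethylsilyl)phenyl N-isopropylcarbamate | COc1ccc([Si](C)(C)C)c(OC(=O)NC(C)C)c1OC
F11 | step 2 | 2,3-dimethoxy-6-(trimethylsilyl)phenol | COc1ccc([Si](C)(C)C)c(O)c1OC
F12 | step 2 | 2,3-dimethoxy-6-(trimethylsilyl)phenyl trifluoromethanesulfonate | COc1ccc([Si](C)(C)C)c(OS(=O)(=O)C(F)(F)F)c1OC
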